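(All runs were generated by integration on assumed constants.)

I counted time in a single unit for these flasks, the half-life of the starting material under the partner, and asked what else happens inside it.

| flask | starting material | partner | second reagent | protic impurity | remark | time |
|---|---|---|---|---|---|---|
| Friday's | 0.20 M | 1.2 equiv | 0.95 equiv | 0.20 M | run made earlier |  |
| Saturday's | 0.20 M | 1.2 equiv | 1.4 equiv | 0.20 M | run made earlier |  |
| red | 0.20 M | 1.20 equiv | 0.950 equiv | 0.200 M | one stirred flow tank at steady state, fed with the mixture as stated, mean residence time 25 h |  |
| green | 0.20 M | 1.20 equiv | 0.950 equiv | 0.200 M | a closed flask charged with all of it at once and left for 25 h | 25 h |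
| ochre | 0.20 M | 1.20 equiv | 0.950 equiv (fed, over 20.0 h) | 0.200 M | a stirred flask in which second reagent is dosed at a steady rate over 20.0 h without added volume, worked up at 25 h | 25 h |
| grey | 0.20 M (fed, over 20.0 h) | 1.20 equiv | 0.950 equiv | 0.200 M | all but starting material at the start; starting material goes in evenly over 20.0 h, the run ends at 25 h | 25 h |

- Friday's (time / h: intermediate / %, target / %): 2.00: 33.9, 0; 5.00: 55.6, 3.1; 10.0: 67.5, 3.7; 25.0: 74.4, 3.0
- Saturday's (time / h: intermediate / %, target / %): 0.200: 5.1, 0; 0.500: 10.8, 0; 1.00: 20.9, 0; 2.50: 36.9, 0.5

(standard deviation of a reading: 1 percentage point)

- the set-up with the highest amount of intermediate at the outlet or at the end, in percent of the starting material put in ("none" if the first two lie within 2 percentage points) (red / green / ochre / grey / none)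
- amount of intermediate at the outlet or at the end, in percent of the starting material put in, red
- amount of intermediate at the outlet or at the end, in percent of the starting material put in, green
- amount of intermediate at the outlet or at the end, in percent of the starting material put in, ochre
- amount of intermediate at the outlet or at the end, in percent of the starting material put in, grey

- the stated concentrations are those of everything mixed, before any reaction; amounts are the same in each set-up
- what was read earlier has a scatter of 1 percentage point, one standard deviation
- the feed brings no volume worth counting
- the earlier runs were made in a closed, stirred flask

How long does the starting material last? Friday's reading of 33.9% intermediate at 2.00 h, read as second order in starting material and partner, gave a rate constant k = 1.03 /M/h. With the partner held at its charge, a pseudo-first-order view, that is t_A = 2.82 h, the half-life of the starting material under the partner step.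

How much of the charge goes astray? The same k carried to 25.0 h reckoned a conversion of 91.5%, but Friday read 77.4% as intermediate and target together, a gap of 14 percentage points.

Can timing recover that gap? I suspected the second reagent acting on the starting material, though the two runs leave this open. Green is Friday's recipe and holds its full charge of second reagent from the start, whereas in ochre the pump delivers 14.1% of it within one t_A, since t_A is shorter than the dosing time. On that assumption I ranked ochre first, above green.

The forecast gave 57% for red, 75% for green, 76% for ochre and 68% for grey, with none as best, saying “dosing changes little, perhaps slightly less target”; there it and I parted.

The flasks gave 59.1% for red, 74.6% for green, 80.2% for ochre and 72.2% for grey, so ochre came first, 5.6 points above green.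

    starting material + partner → intermediate (k = 1.08 /M/h)
    second reagent + intermediate → target (k = 0.100 /M/h)
    starting material + second reagent → side product (k = 0.251 /M/h)
    target → over-reaction product (k = 0.118 /h)
    second reagent + protic impurity → quenched reagent (k = 0.678 /M/h)

In green, with the other concentrations as charged, the half-life of starting material was 2.7 h by the partner step alone and 15 h by the step to side product alone, the first shorter by a factor of 5.44. In grey, the last starting material fed had 1.77 units of t_A before the end.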